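The dihydrofuran ring is disconnected at O1–C7a and C3–C3a. The feature exploited is that O1, C2 and C3 map onto the oxirane ring of a trans-stilbene oxide. Their two anchor points on ring A, C7a and C3a, are ortho to each other, like the two carbons of an aryne. A single fluoride-triggered step lets 4-chlorobenzyne insert into the C3–O bond of an enantiopure (R,R)-epoxide. Both bonds form, the five-membered ring closes, C2 is carried over and C3 is set trans. The epoxide bears an electron-poor 3,4-bis(mesyloxy)phenyl group (ring B) on C2 and a 3,5-dimethoxyphenyl group (ring C) on C3. The chlorine becomes the C5 handle for the styryl arm (ring D).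

Key step: step 6

**Labels.** Benzofuran numbering is used (O1, C2, C3, C3a, C4–C7, C7a).
- Ring A is the benzo ring.
- Ring B is the 3,4-dioxygenated aryl on C2.
- Ring C is the 3,5-dioxygenated aryl on C3.
- Ring D is the aryl of the (E)-styryl group on C5.
- The target is the trans-(2S,3S) isomer.

**Design points.**
- (a) The stilbene is built by a Heck reaction, not by a phosphonate carbanion, because strong bases strip aryl mesylates through sulfene elimination. One commercial styrene serves both Heck steps.
- (b) Meta-methoxy groups do not stabilise a benzylic cation. The C3/C2 discrimination therefore comes from destabilising C2, and sulfonates are kept on ring B for that reason. Acyloxy groups would still donate to a para cation.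
- (c) The methyl ethers are cleaved before the sulfonates. While ring B is electron-poor, the benzylic C2–O1 bond cannot ionise under BBr3.

**Remarks on the chemistry.**
- The D-fructose-derived ketone is assumed to give the same (R,R) sense of induction as on parent trans-stilbene.
- A remote chlorine is assumed to be only a weak director of aryne orientation.

Step 1
Reactants: 1 4-bromobenzene-1,2-diol (4-bromocatechol)
Product: 2 4-bromo-1,2-phenylene dimethanesulfonate
Conditions: MsCl (2.5 equiv), Et3N (3 equiv), CH2Cl2, 0 °C to rt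
Reagents that add atoms: methanesulfonyl chloride, CS(=O)(=O)Cl
Why: Routine O-sulfonylation of both phenols; the mesylates make ring B electron-poor, as step 6 requires, and are inert to palladium/phosphine catalysis, dioxirane, fluoride and BBr3.

Step 2
Reactants: 2 4-bromo-1,2-phenylene dimethanesulfonate; 3 3,5-dimethoxystyrene
Product: 4 (E)-4-[2-(3,5-dimethoxyphenyl)ethenyl]-1,2-phenylene dimethanesulfonate
Conditions: Pd(OAc)2 (2 mol %), P(o-tol)3 (6 mol %), Et3N (2 equiv), DMF, 90 °C; recrystallise
Reagents that add atoms: none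
Why: Mizoroki–Heck reaction of an electron-poor aryl bromide with a styrene, in which insertion at the terminal carbon and syn β-hydride elimination give the (E)-stilbene, and whose amine base spares the mesylates.

Step 3
Reactants: 4 (E)-4-[2-(3,5-dimethoxyphenyl)ethenyl]-1,2-phenylene dimethanesulfonate
Product: 5 (2R,3R)-2-[3,4-bis(methanesulfonyloxy)phenyl]-3-(3,5-dimethoxyphenyl)oxirane
Conditions: D-fructose-derived Shi ketone (1,2:4,5-di-O-isopropylidene-β-D-erythro-2,3-hexodiulo-2,6-pyranose, 0.3 equiv), KHSO5 (as 2KHSO5·KHSO4·K2SO4), K2CO3, n-Bu4NHSO4 (cat.), aq. Na2B4O7/Na2H2edta buffer (pH 10.5), MeCN–dimethoxymethane, 0 °C; recrystallise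
Reagents that add atoms: potassium peroxymonosulfate, [K+].[O-]S(=O)(=O)OO
Why: Shi asymmetric epoxidation, in which the dioxirane made in situ delivers oxygen through a spiro transition state to one face of a trans-disubstituted alkene (the best substrate class for this ketone); the D-fructose series gives the (R,R)-oxide of trans-stilbenes, which fixes C2 for good and C3 provisionally, and syn addition keeps the trans geometry.

Step 4
Reactants: 6 2-bromo-4-chlorophenol
Product: 7 (2-bromo-4-chlorophenoxy)trimethylsilane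
Conditions: HN(SiMe3)2 (0.7 equiv), THF, reflux; evaporate
Reagents that add atoms: hexamethyldisilazane, C[Si](C)(C)N[Si](C)(C)C
Why: Silylation of a phenol with hexamethyldisilazane is clean, ammonia being the only by-product, so crude 7 can be used after evaporation.

Step 5
Reactants: 7 (2-bromo-4-chlorophenoxy)trimethylsilane
Product: 10 4-chloro-2-(trimethylsilyl)phenyl trifluoromethanesulfonate, via aryllithium 8 (not isolated), via lithium 4-chloro-2-(trimethylsilyl)phenolate 9 (not isolated)
Conditions: n-BuLi (1.1 equiv), THF, −78 °C; then Tf2O (1.2 equiv), −78 °C to rt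
Reagents that add atoms: trifluoromethanesulfonic anhydride, O=S(=O)(OS(=O)(=O)C(F)(F)F)C(F)(F)F
Why: Bromine–lithium exchange, at −78 °C much faster than any reaction at the C–Cl bond, triggers a retro-Brook 1,3-shift of silicon from oxygen to carbon, and the phenolate is trapped with Tf2O, the standard entry to Kobayashi aryne precursors.

Step 6
Reactants: 5 (2R,3R)-2-[3,4-bis(methanesulfonyloxy)phenyl]-3-(3,5-dimethoxyphenyl)oxirane; 10 4-chloro-2-(trimethylsilyl)phenyl trifluoromethanesulfonate
Product: 13 (2S,3S)-5-chloro-2-[3,4-bis(methanesulfonyloxy)phenyl]-3-(3,5-dimethoxyphenyl)-2,3-dihydrobenzofuran, via 4-chlorobenzyne 11 (not isolated), via oxiranium aryl-anion zwitterion 12 (not isolated)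
Conditions: CsF (5 equiv), dry MeCN (0.4 M in 5), 0 °C to rt, 10 (2.5 equiv) added by syringe pump over 6 h
Reagents that add atoms: none
Why: Fluoride attacks the silicon of 10 and loss of triflate releases 4-chlorobenzyne 11; the oxygen of 5 adds to the aryne carbon para to chlorine to give the O-aryl oxiranium/aryl-anion zwitterion 12, the benzylic C3–O bond ionises, and the carbanion at C3a bonds to C3, so that O1–C7a and C3–C3a arise in the same flask. The closest known reaction is the fluoride-induced insertion of arynes into the benzylic C–O bond of styrene oxide, which gives 3-aryl-2,3-dihydrobenzofurans; here it is applied to an internal, enantiopure trans-diaryl epoxide. The dihydrofuran ring closes by stepwise cation–anion recombination (SN1-like, formally 5-exo-trig on the quinoid form of the benzylic cation), because the short O1–C7a tether cannot place C3a behind the C3–O bond for an SN2 displacement. C2 is only carried over, as the C2–O1 bond stays intact throughout (R in 5 and S in 13 describe the same arrangement, only the CIP ranking changes), whereas the new centre C3 is controlled by C2: C3a bonds to the flat C3 on the face that turns ring C away from ring B, which is also the result of front-side collapse of a tight ion pair, so trans-13 is expected either way. Of the selectivities needed, C3–O over C2–O cleavage is secured by the two sulfonates, which disfavour positive charge next to ring B far more than two meta-methoxy groups do next to ring C, and closure ahead of proton transfer or hydride shift is favoured by its intramolecular nature, a high epoxide concentration and slow release of 11. Aryne orientation rests only on the electron-withdrawing σ-effect of chlorine, which places the carbanion at the nearer C3a and the oxygen at C7a; this bias is expected to be modest, so removal of the 6-chloro regioisomer by chromatography and crystallisation is part of the plan.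

Step 7
Reactants: 13 (2S,3S)-5-chloro-2-[3,4-bis(methanesulfonyloxy)phenyl]-3-(3,5-dimethoxyphenyl)-2,3-dihydrobenzofuran; 3 3,5-dimethoxystyrene
Product: 14 (2S,3S)-2-[3,4-bis(methanesulfonyloxy)phenyl]-3-(3,5-dimethoxyphenyl)-5-[(E)-2-(3,5-dimethoxyphenyl)ethenyl]-2,3-dihydrobenzofuran
Conditions: 3 (1.5 equiv), Pd2(dba)3 (2.5 mol %), P(t-Bu)3 (10 mol %), Cy2NMe (1.5 equiv), 1,4-dioxane, 110 °C
Reagents that add atoms: none
Why: Mizoroki–Heck reaction of an electron-rich aryl chloride, made possible by the bulky electron-rich P(t-Bu)3, which allows oxidative addition of zerovalent palladium to C–Cl while leaving aryl mesylate C–O bonds alone; the (E)-alkene follows from syn insertion and syn β-hydride elimination, and neither C2 nor C3 has an acidic or ionisable bond under a hindered amine.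

Step 8
Reactants: 14 (2S,3S)-2-[3,4-bis(methanesulfonyloxy)phenyl]-3-(3,5-dimethoxyphenyl)-5-[(E)-2-(3,5-dimethoxyphenyl)ethenyl]-2,3-dihydrobenzofuran
Product: 15 (2S,3S)-2-[3,4-bis(methanesulfonyloxy)phenyl]-3-(3,5-dihydroxyphenyl)-5-[(E)-2-(3,5-dihydroxyphenyl)ethenyl]-2,3-dihydrobenzofuran
Conditions: BBr3 (10 equiv), CH2Cl2, −78 °C to rt; ice-water quench
Reagents that add atoms: none
Why: Lewis-acid ether cleavage (boron binds the methoxy oxygen, bromide attacks methyl by SN2), run before sulfonate removal on purpose: with ring B still electron-poor the benzylic C2–O1 bond cannot ionise, so the ring and both stereocentres should survive, and aryl mesylates do not react with BBr3.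

Step 9
Reactants: 15 (2S,3S)-2-[3,4-bis(methanesulfonyloxy)phenyl]-3-(3,5-dihydroxyphenyl)-5-[(E)-2-(3,5-dihydroxyphenyl)ethenyl]-2,3-dihydrobenzofuran
Product: 16 (2S,3S)-2-(3,4-dihydroxyphenyl)-3-(3,5-dihydroxyphenyl)-5-[(E)-2-(3,5-dihydroxyphenyl)ethenyl]-2,3-dihydrobenzofuran (CNP0207985.1)
Conditions: KOH (2 M aq., 15 equiv), MeOH–THF, degassed, argon, 45 °C; then 1 M HCl, 0 °C, to pH 3
Reagents that add atoms: none
Why: Alkaline hydrolysis of aryl sulfonates by hydroxide attack at sulfur with S–O cleavage, so the aryl oxygens stay in place; exclusion of oxygen and a moderate temperature guard the phenolates against oxidation and against ring opening through a para-quinone methide, and hydroxide does not deprotonate C2 or C3.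

**Compound list**
1 | 4-bromobenzene-1,2-diol | Oc1ccc(Br)cc1O | starting material
2 | 4-bromo-1,2-phenylene dimethanesulfonate | CS(=O)(=O)Oc1ccc(Br)cc1OS(C)(=O)=O | intermediate
3 | 3,5-dimethoxystyrene | C=Cc1cc(OC)cc(OC)c1 | starting material
4 | (E)-4-[2-(3,5-dimethoxyphenyl)ethenyl]-1,2-phenylene dimethanesulfonate | COc1cc(OC)cc(/C=C/c2ccc(OS(C)(=O)=O)c(OS(C)(=O)=O)c2)c1 | intermediate
5 | (2R,3R)-2-[3,4-bis(methanesulfonyloxy)phenyl]-3-(3,5-dimethoxyphenyl)oxirane | COc1cc(OC)cc(c1)[C@@H]2[C@@H](c3ccc(OS(C)(=O)=O)c(OS(C)(=O)=O)c3)O2 | intermediate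
6 | 2-bromo-4-chlorophenol | Oc1ccc(Cl)cc1Br | starting material
7 | (2-bromo-4-chlorophenoxy)trimethylsilane | C[Si](C)(C)Oc1ccc(Cl)cc1Br | intermediate
8 | [5-chloro-2-(trimethylsilyloxy)phenyl]lithium | [Li]c1cc(Cl)ccc1O[Si](C)(C)C | intermediate
9 | lithium 4-chloro-2-(trimethylsilyl)phenolate | [Li+].[O-]c1ccc(Cl)cc1[Si](C)(C)C | intermediate
10 | 4-chloro-2-(trimethylsilyl)phenyl trifluoromethanesulfonate | C[Si](C)(C)c1cc(Cl)ccc1OS(=O)(=O)C(F)(F)F | intermediate
11 | 4-chlorobenzyne (4-chloro-1,2-didehydrobenzene) | ClC1=CC#CC=C1 | intermediate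
12 | (2R,3R)-oxiranium zwitterion from 5 and 11, O-bound 4-chlorophenyl with the carbanion at its C2 | COc1cc(OC)cc(c1)[C@@H]2[C@@H](c3ccc(OS(C)(=O)=O)c(OS(C)(=O)=O)c3)[O+]2c4ccc(Cl)c[c-]4 | intermediate
13 | (2S,3S)-5-chloro-2-[3,4-bis(methanesulfonyloxy)phenyl]-3-(3,5-dimethoxyphenyl)-2,3-dihydrobenzofuran | Clc1ccc2c(c1)[C@H](c1cc(OC)cc(OC)c1)[C@@H](c1ccc(OS(C)(=O)=O)c(OS(C)(=O)=O)c1)O2 | intermediate
14 | (2S,3S)-2-[3,4-bis(methanesulfonyloxy)phenyl]-3-(3,5-dimethoxyphenyl)-5-[(E)-2-(3,5-dimethoxyphenyl)ethenyl]-2,3-dihydrobenzofuran | COc1cc(OC)cc(/C=C/c2ccc3c(c2)[C@H](c2cc(OC)cc(OC)c2)[C@@H](c2ccc(OS(C)(=O)=O)c(OS(C)(=O)=O)c2)O3)c1 | intermediate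
15 | (2S,3S)-2-[3,4-bis(methanesulfonyloxy)phenyl]-3-(3,5-dihydroxyphenyl)-5-[(E)-2-(3,5-dihydroxyphenyl)ethenyl]-2,3-dihydrobenzofuran | Oc1cc(O)cc(/C=C/c2ccc3c(c2)[C@H](c2cc(O)cc(O)c2)[C@@H](c2ccc(OS(C)(=O)=O)c(OS(C)(=O)=O)c2)O3)c1 | intermediate
16 | (2S,3S)-2-(3,4-dihydroxyphenyl)-3-(3,5-dihydroxyphenyl)-5-[(E)-2-(3,5-dihydroxyphenyl)ethenyl]-2,3-dihydrobenzofuran | Oc1cc(O)cc(/C=C/c2ccc3c(c2)[C@H](c2cc(O)cc(O)c2)[C@@H](c2ccc(O)c(O)c2)O3)c1 | target

Total step count: 9.
Longest linear sequence: 7 (steps 1, 2, 3, 6, 7, 8, 9).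

**Steps most likely to fail**

**Step 6.**
- What may go wrong: weak control over the orientation in which the unsymmetrical aryne accepts the oxygen. Protonation of the aryl anion (by solvent or a mesyl CH3 group) or a 1,2-hydride shift may outrun ring closure. The trans preference may also erode.
- Fallback: intramolecular carbene C–H insertion. It sets out from 6 and comes back to the route at 16.
- Double lithiation of 6 (n-BuLi, 2.2 equiv, THF, −78 °C) and acylation with 3,5-dimethoxy-N-methoxy-N-methylbenzamide should give (5-chloro-2-hydroxyphenyl)(3,5-dimethoxyphenyl)methanone F1.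
- O-alkylation with 3,4-dimethoxybenzyl chloride (K2CO3, DMF) gives [5-chloro-2-(3,4-dimethoxybenzyloxy)phenyl](3,5-dimethoxyphenyl)methanone F2.
- Hydrazine hydrate (EtOH, AcOH, reflux) gives its hydrazone F3.
- MnO2 (CH2Cl2, 0 °C) oxidises F3 to the diaryldiazomethane F4, which is not isolated. It is treated with the antipode of Rh2(PTAD)4 (dirhodium tetrakis[N-phthaloyl(adamantan-1-yl)glycinate], 1 mol %) that sets 3S.
- The donor/donor carbene inserts into the benzylic ether C–H bond to give cis-(2R,3S)-5-chloro-2-(3,4-dimethoxyphenyl)-3-(3,5-dimethoxyphenyl)-2,3-dihydrobenzofuran F5.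
- CF3CO2H in CH2Cl2 epimerises C2 by reversible ionisation of C2–O1, now assisted by the electron-rich ring B, to the trans-(2S,3S) isomer F6.
- Heck coupling with 3 as in step 7 gives the (2S,3S)-hexamethyl ether F7, and BBr3 (−78 to 0 °C) gives 16.

**Step 7.**
- What may go wrong: sluggish oxidative addition to the electron-rich aryl chloride, catalyst decay and styrene polymerisation at the temperature needed.
- Fallback: cross-coupling of a preformed alkenylboron reagent in place of C–H alkenylation. It sets out from 13 and comes back at 14.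
- Cross-metathesis of 3 with 2-ethenyl-4,4,5,5-tetramethyl-1,3,2-dioxaborolane (second-generation Grubbs catalyst, CH2Cl2, reflux) should give (E)-2-[2-(3,5-dimethoxyphenyl)ethenyl]-4,4,5,5-tetramethyl-1,3,2-dioxaborolane F8.
- Suzuki–Miyaura coupling of F8 with 13 (Pd(OAc)2, SPhos, K3PO4, 1,4-dioxane, 80 °C) gives 14, with the alkene geometry already fixed in the reagent.

**Step 9.**
- What may go wrong: slow cleavage of the second sulfonate next to a phenolate, which would call for harsher base. That would bring oxidative degradation of the polyphenolate and ring opening through a quinone methide.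
- Fallback: eliminative sulfonate removal before demethylation, so that the free hexaphenol never meets base. It sets out from 14 and comes back at 16.
- LiN(i-Pr)2 (5 equiv, THF, −78 to 0 °C) removes both mesylates by E1cB loss of sulfene. This gives (2S,3S)-2-(3,4-dihydroxyphenyl)-3-(3,5-dimethoxyphenyl)-5-[(E)-2-(3,5-dimethoxyphenyl)ethenyl]-2,3-dihydrobenzofuran F9.
- BBr3 (CH2Cl2, −78 to 0 °C) first ties the catechol up as a cyclic bromoborate, which damps its donor power towards C2. It then cleaves the four methyl ethers to give 16 after acidic aqueous work-up.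

**Further compounds**
F1 | step 6 | (5-chloro-2-hydroxyphenyl)(3,5-dimethoxyphenyl)methanone | COc1cc(OC)cc(c1)C(=O)c1cc(Cl)ccc1O
F2 | step 6 | [5-chloro-2-(3,4-dimethoxybenzyloxy)phenyl](3,5-dimethoxyphenyl)methanone | COc1cc(OC)cc(c1)C(=O)c1cc(Cl)ccc1OCc1ccc(OC)c(OC)c1
F3 | step 6 | hydrazone of F2 | COc1cc(OC)cc(c1)C(=NN)c1cc(Cl)ccc1OCc1ccc(OC)c(OC)c1
F4 | step 6 | [5-chloro-2-(3,4-dimethoxybenzyloxy)phenyl](3,5-dimethoxyphenyl)diazomethane | COc1cc(OC)cc(c1)C(=[N+]=[N-])c1cc(Cl)ccc1OCc1ccc(OC)c(OC)c1
F5 | step 6 | cis-(2R,3S)-5-chloro-2-(3,4-dimethoxyphenyl)-3-(3,5-dimethoxyphenyl)-2,3-dihydrobenzofuran | Clc1ccc2c(c1)[C@H](c1cc(OC)cc(OC)c1)[C@H](c1ccc(OC)c(OC)c1)O2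
F6 | step 6 | trans-(2S,3S)-5-chloro-2-(3,4-dimethoxyphenyl)-3-(3,5-dimethoxyphenyl)-2,3-dihydrobenzofuran | Clc1ccc2c(c1)[C@H](c1cc(OC)cc(OC)c1)[C@@H](c1ccc(OC)c(OC)c1)O2
F7 | step 6 | (2S,3S)-2-(3,4-dimethoxyphenyl)-3-(3,5-dimethoxyphenyl)-5-[(E)-2-(3,5-dimethoxyphenyl)ethenyl]-2,3-dihydrobenzofuran | COc1cc(OC)cc(/C=C/c2ccc3c(c2)[C@H](c2cc(OC)cc(OC)c2)[C@@H](c2ccc(OC)c(OC)c2)O3)c1
F8 | step 7 | (E)-2-[2-(3,5-dimethoxyphenyl)ethenyl]-4,4,5,5-tetramethyl-1,3,2-dioxaborolane | COc1cc(OC)cc(/C=C/B2OC(C)(C)C(C)(C)O2)c1
F9 | step 9 | (2S,3S)-2-(3,4-dihydroxyphenyl)-3-(3,5-dimethoxyphenyl)-5-[(E)-2-(3,5-dimethoxyphenyl)ethenyl]-2,3-dihydrobenzofuran | COc1cc(OC)cc(/C=C/c2ccc3c(c2)[C@H](c2cc(OC)cc(OC)c2)[C@@H](c2ccc(O)c(O)c2)O3)c1
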